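**Plan**

Labels (primes for the saturated-lactone half): C10 = C(CH3)(vinyl), C1 = vinyl CH on C10, C5 = CH–isopropenyl, C8 = CH–O, C7 = ring carbon bearing C11, C12 = lactone C=O, C13/C13' = the CH2–CH2 link; ring A = cyclohexane of the butenolide half, ring B = butenolide, ring A' = cyclohexane of the saturated half.
Cuts: C7=C11 and O8–C12 of ring B (intramolecular Horner–Wadsworth–Emmons), then C13–C13' (radical conjugate addition to the C11'=C13' methylene lactone), then C7'–C11' and O8'–C12' in the saturated half, and in both cyclohexanes the C5–isopropenyl bond and the O–C8 bond of a temporary lactone.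
Feature: in ring A the oxygen on C8 is cis-1,3 to C1 and the isopropenyl on C5 is trans to C1, so a γ-lactone bridge C1(=O)–O–C8, absent from the target, can be closed by bromolactonisation of achiral 1-methylcyclohexa-2,5-diene-1-carboxylic acid; ring A' has the same C10/C5 pattern in the opposite absolute sense and comes from the mirror-image bromolactone.
Forward: Birch methylation; bridging lactone (both antipodes); ring A taken to a ketol; ring A' opened, oxidised at C8', alkylated at C7', closed to the cis-fused lactone and methylenated; radical coupling joins C13 to C13'; esterification and olefination close ring B last.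
Stereochemistry: the catalyst sets C10 and, through the bridge, C8; the bridge steers isopropenyl to C5; in ring A' C7' is set by equilibration (equatorial), C8' by hydride attack anti to the axial methyl, C11' by hydrogen transfer on the convex face.

Key step: step 2

Remark: (DHQD)2PHAL is taken to give the (1S,5S,8S) bromolactone; if the sense of induction is the reverse, the two ligands change places between steps 2 and 10.

**Route**

Step 1
Reactants: 1 benzoic acid; 2 iodomethane
Product: 3 1-methylcyclohexa-2,5-diene-1-carboxylic acid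
Conditions: Li, NH3(l)/THF, −78 °C; MeI, −78 → 23 °C; aq. HCl
Reagents that add atoms: iodomethane (2), CI
Why: Birch reduction stops at the 1,4-dihydro stage because the carboxylate-stabilised dianion is an enolate, and its C-methylation at the ipso carbon (Birch reductive alkylation) should give the achiral diene acid with a mirror plane and no stereocentre.

Step 2
Reactants: 3 1-methylcyclohexa-2,5-diene-1-carboxylic acid; 4 N-bromosuccinimide
Product: 5 (1S,5S,8S)-8-bromo-1-methyl-6-oxabicyclo[3.2.1]oct-2-en-7-one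
Conditions: NBS (1.1 equiv), (DHQD)2PHAL (10 mol %), CHCl3/n-hexane 1:1, −40 °C
Reagents that add atoms: N-bromosuccinimide (4), O=C1CCC(=O)N1Br
Why: The quinuclidine of the catalyst holds the acid as a chiral ammonium carboxylate ion pair while NBS is activated in the same pocket, so a bromonium ion forms on one of the two enantiotopic ring alkenes and the bound carboxylate opens it anti at the carbon remote from C1. The closest known reaction type is the cinchona-alkaloid-catalysed enantioselective halolactonisation that desymmetrises 1-substituted cyclohexa-2,5-diene-1-carboxylic acids. The one ring that closes is the γ-lactone, formed in a 5-endo sense with respect to the brominated alkene, which is preferred over 4-exo closure to a strained β-lactone. The quaternary centre C1 of 5 (C10 of the target) is set by the catalyst through its choice of alkene, the C5–O centre (C8 of the target) follows from it because the one-carbon tether lets the carboxylate reach only the ring face on which it stands, and the C8–Br centre (removed in step 3) follows from anti addition. The step needs enantiotopic-group selectivity, γ- over β-lactone regioselectivity and a stop after one bromination; the mirror plane of 3 leaves the catalyst as the only element that tells the alkenes apart, and the remaining alkene of 5 has lost its internal nucleophile and is inductively deactivated, so it should not react at −40 °C.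

Step 3
Reactants: 5 (1S,5S,8S)-8-bromo-1-methyl-6-oxabicyclo[3.2.1]oct-2-en-7-one
Product: 6 (1S,5S)-1-methyl-6-oxabicyclo[3.2.1]oct-2-en-7-one
Conditions: Bu3SnH (1.5 equiv, 0.5 M), AIBN (10 mol %), benzene, 80 °C
Reagents that add atoms: none
Why: Radical-chain hydrodebromination with Bu3SnH leaves lactone and alkene untouched, and at this stannane concentration hydrogen transfer should outrun 3-exo closure of the homoallylic radical; the C–Br stereocentre disappears and no new one forms.

Step 4
Reactants: 6 (1S,5S)-1-methyl-6-oxabicyclo[3.2.1]oct-2-en-7-one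
Product: 7 (1S,5R)-1-methyl-6-oxabicyclo[3.2.1]oct-2-ene-4,7-dione
Conditions: Rh2(cap)4 (1 mol %, cap = caprolactamate), t-BuOOH (70% aq., 5 equiv), K2CO3 (0.5 equiv), CH2Cl2, 23 °C
Reagents that add atoms: tert-butyl hydroperoxide, CC(C)(C)OO
Why: Dirhodium-caprolactamate-catalysed allylic oxidation abstracts hydrogen from C4, the only allylic CH2 (C1 is quaternary), and the allyl radical should be oxygenated at this less hindered terminus to place the enone carbonyl at C4 (C7 of the target); no stereocentre changes, the C5 descriptor switching through priorities only.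

Step 5
Reactants: 7 (1S,5R)-1-methyl-6-oxabicyclo[3.2.1]oct-2-ene-4,7-dione; 8 isopropenylmagnesium bromide
Product: 10 (1S,2R,5R)-1-methyl-2-(prop-1-en-2-yl)-6-oxabicyclo[3.2.1]octane-4,7-dione, via trimethylsilyl enol ether 9 (not isolated)
Conditions: CH2=C(CH3)MgBr (1.5 equiv), CuBr·SMe2 (20 mol %), Me3SiCl (2 equiv), THF, −78 → −40 °C; 1 M HCl
Reagents that add atoms: isopropenylmagnesium bromide (8), CC(=C)[Mg]Br
Why: Copper-catalysed, Me3SiCl-accelerated conjugate addition should deliver isopropenyl to C2 on the face anti to the two-atom lactone bridge, the facial bias known from additions to levoglucosenone-type bridged enones, which sets C2 (C5 of the target) trans to the lactone carbonyl carbon while the hindered lactone is not attacked at low temperature.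

Step 6
Reactants: 10 (1S,2R,5R)-1-methyl-2-(prop-1-en-2-yl)-6-oxabicyclo[3.2.1]octane-4,7-dione
Product: 11 (1'S,2'R,5'R)-1'-methyl-2'-(prop-1-en-2-yl)spiro[1,3-dioxolane-2,4'-[6]oxabicyclo[3.2.1]octan]-7'-one
Conditions: Me3SiOCH2CH2OSiMe3 (2 equiv), Me3SiOTf (5 mol %), CH2Cl2, −78 → −20 °C
Reagents that add atoms: 1,2-bis(trimethylsilyloxy)ethane, C[Si](C)(C)OCCO[Si](C)(C)C
Why: Noyori ketalisation under aprotic conditions masks the ketone without isomerising the isopropenyl group or opening the lactone, so that the lactone alone can be reduced next; no stereocentre is touched.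

Step 7
Reactants: 11 (1'S,2'R,5'R)-1'-methyl-2'-(prop-1-en-2-yl)spiro[1,3-dioxolane-2,4'-[6]oxabicyclo[3.2.1]octan]-7'-one
Product: 12 (1'S,2'R,5'R)-1'-methyl-2'-(prop-1-en-2-yl)spiro[1,3-dioxolane-2,4'-[6]oxabicyclo[3.2.1]octan]-7'-ol (anomer mixture)
Conditions: i-Bu2AlH (1.2 equiv), CH2Cl2, −78 °C; aq. KNaC4H4O6
Reagents that add atoms: none
Why: Partial lactone reduction with i-Bu2AlH at −78 °C stops at the aluminium lactolate, which the bridged ring keeps from collapsing, so the lactol should be obtained as an inconsequential anomer mixture.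

Step 8
Reactants: 12 (1'S,2'R,5'R)-1'-methyl-2'-(prop-1-en-2-yl)spiro[1,3-dioxolane-2,4'-[6]oxabicyclo[3.2.1]octan]-7'-ol; 13 methyltriphenylphosphonium bromide
Product: 14 (6R,8R,9R)-8-ethenyl-8-methyl-9-(prop-1-en-2-yl)-1,4-dioxaspiro[4.5]decan-6-ol
Conditions: Ph3PCH3Br (4 equiv), KOt-Bu (3.8 equiv), THF, 0 → 60 °C
Reagents that add atoms: methyltriphenylphosphonium bromide (13), C[P+](c1ccccc1)(c1ccccc1)c1ccccc1.[Br-]
Why: Wittig methylenation of the ring-opened hydroxy aldehyde tautomer turns the former lactone carbon into the vinyl CH and frees the C8 hydroxyl, the aldehyde being non-enolisable so that the quaternary centre cannot epimerise.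

Step 9
Reactants: 14 (6R,8R,9R)-8-ethenyl-8-methyl-9-(prop-1-en-2-yl)-1,4-dioxaspiro[4.5]decan-6-ol
Product: 15 (2R,4R,5R)-4-ethenyl-2-hydroxy-4-methyl-5-(prop-1-en-2-yl)cyclohexan-1-one
Conditions: 1 M aq. HCl, THF, 23 °C
Reagents that add atoms: water, O
Why: Mild acid-catalysed ketal hydrolysis should unveil the α-ketol, whose hydroxyl is equatorial and so already in the thermodynamically preferred configuration, while the 1,1-disubstituted alkene tolerates dilute acid at 23 °C.

Step 10
Reactants: 3 1-methylcyclohexa-2,5-diene-1-carboxylic acid; 4 N-bromosuccinimide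
Product: 16 (1R,5R,8R)-8-bromo-1-methyl-6-oxabicyclo[3.2.1]oct-2-en-7-one
Conditions: NBS (1.1 equiv), (DHQ)2PHAL (10 mol %), CHCl3/n-hexane 1:1, −40 °C
Reagents that add atoms: N-bromosuccinimide (4), O=C1CCC(=O)N1Br
Why: The same enantioselective bromolactonisation as in step 2 with the pseudo-enantiomeric ligand should select the other enantiotopic alkene and give the mirror-image γ-lactone, again with O cis to the carboxyl carbon and Br anti to O.

Step 11
Reactants: 16 (1R,5R,8R)-8-bromo-1-methyl-6-oxabicyclo[3.2.1]oct-2-en-7-one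
Product: 17 (1R,5R)-1-methyl-6-oxabicyclo[3.2.1]oct-2-en-7-one
Conditions: Bu3SnH (1.5 equiv, 0.5 M), AIBN (10 mol %), benzene, 80 °C
Reagents that add atoms: none
Why: Radical-chain hydrodebromination as in step 3, with concentrated stannane suppressing rearrangement of the homoallylic radical; no new stereocentre.

Step 12
Reactants: 17 (1R,5R)-1-methyl-6-oxabicyclo[3.2.1]oct-2-en-7-one
Product: 18 (1R,5S)-1-methyl-6-oxabicyclo[3.2.1]oct-2-ene-4,7-dione
Conditions: Rh2(cap)4 (1 mol %), t-BuOOH (70% aq., 5 equiv), K2CO3 (0.5 equiv), CH2Cl2, 23 °C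
Reagents that add atoms: tert-butyl hydroperoxide, CC(C)(C)OO
Why: Rhodium-catalysed allylic oxidation at the only allylic CH2, as in step 4, should give the enone with the carbonyl at C4.

Step 13
Reactants: 18 (1R,5S)-1-methyl-6-oxabicyclo[3.2.1]oct-2-ene-4,7-dione; 8 isopropenylmagnesium bromide
Product: 20 (1R,2S,5S)-1-methyl-2-(prop-1-en-2-yl)-6-oxabicyclo[3.2.1]octane-4,7-dione, via trimethylsilyl enol ether 19 (not isolated)
Conditions: CH2=C(CH3)MgBr (1.5 equiv), CuBr·SMe2 (20 mol %), Me3SiCl (2 equiv), THF, −78 → −40 °C; 1 M HCl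
Reagents that add atoms: isopropenylmagnesium bromide (8), CC(=C)[Mg]Br
Why: Copper-catalysed conjugate addition anti to the lactone bridge, as in step 5, sets C2 (C5' of the target) trans to the future vinyl group.

Step 14
Reactants: 20 (1R,2S,5S)-1-methyl-2-(prop-1-en-2-yl)-6-oxabicyclo[3.2.1]octane-4,7-dione
Product: 22 (1R,2S,5R)-1-methyl-2-(prop-1-en-2-yl)-6-oxabicyclo[3.2.1]octan-7-one, via tosylhydrazone 21 (not isolated)
Conditions: TsNHNH2 (1.2 equiv), EtOH, 60 °C; evaporate; catecholborane (2 equiv), CHCl3, 0 → 23 °C; NaOAc·3H2O, reflux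
Reagents that add atoms: none
Why: Hydride addition of catecholborane to the tosylhydrazone followed by acetate-induced loss of sulfinate and N2 (Caglioti-type deoxygenation in Kabalka's mild form) turns C=O into CH2 without touching lactone or alkenes, and loss of the neighbouring acyloxy group is blocked because it would need a bridgehead double bond.

Step 15
Reactants: 22 (1R,2S,5R)-1-methyl-2-(prop-1-en-2-yl)-6-oxabicyclo[3.2.1]octan-7-one
Product: 23 (1R,2S,5R)-1-methyl-2-(prop-1-en-2-yl)-6-oxabicyclo[3.2.1]octan-7-ol (anomer mixture)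
Conditions: i-Bu2AlH (1.2 equiv), CH2Cl2, −78 °C; aq. KNaC4H4O6
Reagents that add atoms: none
Why: Partial reduction of the bridged lactone with i-Bu2AlH stops at the lactol as in step 7.

Step 16
Reactants: 23 (1R,2S,5R)-1-methyl-2-(prop-1-en-2-yl)-6-oxabicyclo[3.2.1]octan-7-ol; 13 methyltriphenylphosphonium bromide
Product: 24 (1R,3S,4S)-3-ethenyl-3-methyl-4-(prop-1-en-2-yl)cyclohexan-1-ol
Conditions: Ph3PCH3Br (4 equiv), KOt-Bu (3.8 equiv), THF, 0 → 60 °C
Reagents that add atoms: methyltriphenylphosphonium bromide (13), C[P+](c1ccccc1)(c1ccccc1)c1ccccc1.[Br-]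
Why: Wittig methylenation of the lactol, as in step 8, converts the lactone carbon into the vinyl group on C10' and releases the C8' hydroxyl.

Step 17
Reactants: 24 (1R,3S,4S)-3-ethenyl-3-methyl-4-(prop-1-en-2-yl)cyclohexan-1-ol
Product: 25 (3S,4S)-3-ethenyl-3-methyl-4-(prop-1-en-2-yl)cyclohexan-1-one
Conditions: Dess–Martin periodinane (1.3 equiv), NaHCO3, CH2Cl2, 23 °C
Reagents that add atoms: none
Why: Dess–Martin oxidation under buffered neutral conditions removes the carbinol centre, whose configuration is the wrong one for ring A', and gives a ketone that can be enolised towards C7' and later reduced from the opposite face.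

Step 18
Reactants: 25 (3S,4S)-3-ethenyl-3-methyl-4-(prop-1-en-2-yl)cyclohexan-1-one; 26 methyl bromoacetate
Product: 27 methyl 2-[(1R,4S,5S)-4-ethenyl-4-methyl-2-oxo-5-(prop-1-en-2-yl)cyclohexyl]acetate
Conditions: LiN(i-Pr)2 (1.05 equiv), THF, −78 °C; BrCH2CO2Me (1.2 equiv), DMPU, −78 → −20 °C; then NaOMe (0.2 equiv), MeOH, 23 °C
Reagents that add atoms: methyl bromoacetate (26), COC(=O)CBr
Why: Kinetic deprotonation should occur at C6 of 25 (C7' of the target), away from the quaternary centre, and enolate alkylation with the α-bromo ester followed by base equilibration of the new α-centre places the CH2CO2Me arm equatorial, cis to the isopropenyl group.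

Step 19
Reactants: 27 methyl 2-[(1R,4S,5S)-4-ethenyl-4-methyl-2-oxo-5-(prop-1-en-2-yl)cyclohexyl]acetate
Product: 29 (3aR,5S,6S,7aR)-6-ethenyl-6-methyl-5-(prop-1-en-2-yl)hexahydro-1-benzofuran-2(3H)-one, via hydroxy ester 28 (not isolated)
Conditions: LiBH(s-Bu)3 (1.2 equiv), THF, −78 → 23 °C
Reagents that add atoms: none
Why: The bulky borohydride should attack the ketone from the equatorial direction because the axial face is closed by the syn-axial methyl group, so the axial alkoxide forms cis to the acetate arm and lactonises to the cis-fused γ-lactone (hindered-hydride reduction, then lactonisation), which sets C8' as R.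

Step 20
Reactants: 29 (3aR,5S,6S,7aR)-6-ethenyl-6-methyl-5-(prop-1-en-2-yl)hexahydro-1-benzofuran-2(3H)-one; 30 N,N-dimethylmethyleneiminium iodide
Product: 33 (3aR,5S,6S,7aR)-6-ethenyl-6-methyl-3-methylidene-5-(prop-1-en-2-yl)hexahydro-1-benzofuran-2(3H)-one, via Mannich base 31 (not isolated), via trimethylammonium iodide 32 (not isolated)
Conditions: LiN(i-Pr)2 (1.1 equiv), THF, −78 °C; CH2=NMe2+ I−, −78 → 23 °C; MeI (excess), MeOH, 23 °C; aq. NaHCO3/CH2Cl2
Reagents that add atoms: N,N-dimethylmethyleneiminium iodide (30), C=[N+](C)C.[I-]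
Why: Mannich aminomethylation of the lactone enolate with Eschenmoser's salt, exhaustive N-methylation and base-induced β-elimination is the standard α-methylenation of γ-lactones and removes the transient C3 stereocentre again.

Step 21
Reactants: 34 prop-2-en-1-yl 2-(diethoxyphosphoryl)acetate; 35 tert-butyl bromoacetate
Product: 36 4-tert-butyl 1-prop-2-en-1-yl 2-(diethoxyphosphoryl)butanedioate (racemic)
Conditions: NaH (1.0 equiv), THF, 0 °C; t-BuO2CCH2Br (1.0 equiv), 0 → 23 °C
Reagents that add atoms: tert-butyl bromoacetate (35), CC(C)(C)OC(=O)CBr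
Why: SN2 alkylation of the sodium phosphonoacetate carbanion with the reactive α-bromo ester gives the phosphonosuccinate, whose new stereocentre is racemic and is destroyed in step 27.

Step 22
Reactants: 36 4-tert-butyl 1-prop-2-en-1-yl 2-(diethoxyphosphoryl)butanedioate
Product: 37 3-(diethoxyphosphoryl)-4-oxo-4-(prop-2-en-1-yloxy)butanoic acid
Conditions: CF3CO2H/CH2Cl2 1:3, 23 °C
Reagents that add atoms: none
Why: Acidolysis of the tert-butyl ester by loss of 2-methylpropene leaves the allyl and phosphonate esters intact and is carried out before any acid-sensitive alkene is present.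

Step 23
Reactants: 37 3-(diethoxyphosphoryl)-4-oxo-4-(prop-2-en-1-yloxy)butanoic acid; 38 N-hydroxyphthalimide
Product: 39 4-(1,3-dioxoisoindolin-2-yl) 1-prop-2-en-1-yl 2-(diethoxyphosphoryl)butanedioate
Conditions: N,N'-diisopropylcarbodiimide (1.1 equiv), DMAP (5 mol %), CH2Cl2, 23 °C
Reagents that add atoms: N-hydroxyphthalimide (38), ON1C(=O)c2ccccc2C1=O
Why: Carbodiimide esterification converts the free acid into the redox-active N-acyloxyphthalimide needed for decarboxylative radical generation.

Step 24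
Reactants: 39 4-(1,3-dioxoisoindolin-2-yl) 1-prop-2-en-1-yl 2-(diethoxyphosphoryl)butanedioate; 33 (3aR,5S,6S,7aR)-6-ethenyl-6-methyl-3-methylidene-5-(prop-1-en-2-yl)hexahydro-1-benzofuran-2(3H)-one
Product: 40 prop-2-en-1-yl 2-(diethoxyphosphoryl)-4-[(3S,3aR,5S,6S,7aR)-6-ethenyl-6-methyl-2-oxo-5-(prop-1-en-2-yl)octahydro-1-benzofuran-3-yl]butanoate (both epimers at the phosphonate carbon)
Conditions: 39 (1.5 equiv), Ru(bpy)3(PF6)2 (1 mol %), Hantzsch ester (1.5 equiv), i-Pr2NEt (2 equiv), CH2Cl2, blue LEDs, 23 °C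
Reagents that add atoms: none
Why: Single-electron reduction of the N-acyloxyphthalimide releases CO2 and a primary alkyl radical that adds to the terminal carbon of the α-methylene lactone (decarboxylative Giese reaction), forming C13–C13', and hydrogen transfer from the Hantzsch ester to the lactone radical on the convex face of the cis-fused bicycle should set C3 (C11' of the target) as S with its hydrogen cis to the ring-fusion hydrogens.

Step 25
Reactants: 40 prop-2-en-1-yl 2-(diethoxyphosphoryl)-4-[(3S,3aR,5S,6S,7aR)-6-ethenyl-6-methyl-2-oxo-5-(prop-1-en-2-yl)octahydro-1-benzofuran-3-yl]butanoate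
Product: 41 2-(diethoxyphosphoryl)-4-[(3S,3aR,5S,6S,7aR)-6-ethenyl-6-methyl-2-oxo-5-(prop-1-en-2-yl)octahydro-1-benzofuran-3-yl]butanoic acid
Conditions: Pd(PPh3)4 (5 mol %), morpholine (3 equiv), THF, 23 °C; dilute aq. citric acid
Reagents that add atoms: none
Why: In this Tsuji–Trost deallylation zerovalent palladium ionises only the allyl ester and morpholine traps the π-allyl complex, so the acid is freed without the strong acid or base that could harm the alkenes or epimerise C3.

Step 26
Reactants: 41 2-(diethoxyphosphoryl)-4-[(3S,3aR,5S,6S,7aR)-6-ethenyl-6-methyl-2-oxo-5-(prop-1-en-2-yl)octahydro-1-benzofuran-3-yl]butanoic acid; 15 (2R,4R,5R)-4-ethenyl-2-hydroxy-4-methyl-5-(prop-1-en-2-yl)cyclohexan-1-one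
Product: 42 (1R,3R,4R)-3-ethenyl-3-methyl-6-oxo-4-(prop-1-en-2-yl)cyclohexyl 2-(diethoxyphosphoryl)-4-[(3S,3aR,5S,6S,7aR)-6-ethenyl-6-methyl-2-oxo-5-(prop-1-en-2-yl)octahydro-1-benzofuran-3-yl]butanoate
Conditions: EDC·HCl (1.3 equiv), DMAP (0.2 equiv), CH2Cl2, 0 → 23 °C
Reagents that add atoms: none
Why: Steglich-type carbodiimide esterification acylates the equatorial secondary hydroxyl of the ketol with the α-phosphono acid under conditions too mild to enolise the α-ketol, so no stereocentre of either half is disturbed.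

Step 27
Reactants: 42 (1R,3R,4R)-3-ethenyl-3-methyl-6-oxo-4-(prop-1-en-2-yl)cyclohexyl 2-(diethoxyphosphoryl)-4-[(3S,3aR,5S,6S,7aR)-6-ethenyl-6-methyl-2-oxo-5-(prop-1-en-2-yl)octahydro-1-benzofuran-3-yl]butanoate
Product: 43 (3S,3aR,5S,6S,7aR)-6-ethenyl-3-{2-[(5R,6R,7aR)-6-ethenyl-6-methyl-2-oxo-5-(prop-1-en-2-yl)-2,4,5,6,7,7a-hexahydro-1-benzofuran-3-yl]ethyl}-6-methyl-5-(prop-1-en-2-yl)hexahydro-1-benzofuran-2(3H)-one
Conditions: LiCl (5 equiv), DBU (1.5 equiv), MeCN, 0 → 23 °C
Reagents that add atoms: none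
Why: In this intramolecular Horner–Wadsworth–Emmons olefination under Masamune–Roush conditions the lithium-chelated phosphonate carbanion attacks the neighbouring ketone through a five-membered transition state and loss of diethyl phosphate closes ring B as the tetrasubstituted butenolide, the base being too weak to deprotonate the saturated lactone at C11'.

**Compound list**

1 | benzoic acid | OC(=O)c1ccccc1 | starting material
2 | iodomethane | CI | starting material
3 | 1-methylcyclohexa-2,5-diene-1-carboxylic acid | CC1(C=CCC=C1)C(=O)O | intermediate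
4 | N-bromosuccinimide | O=C1CCC(=O)N1Br | starting material
5 | (1S,5S,8S)-8-bromo-1-methyl-6-oxabicyclo[3.2.1]oct-2-en-7-one | O=C1O[C@H]2CC=C[C@]1(C)[C@@H]2Br | intermediate
6 | (1S,5S)-1-methyl-6-oxabicyclo[3.2.1]oct-2-en-7-one | O=C1O[C@H]2CC=C[C@]1(C)C2 | intermediate
7 | (1S,5R)-1-methyl-6-oxabicyclo[3.2.1]oct-2-ene-4,7-dione | O=C1O[C@H]2C(=O)C=C[C@]1(C)C2 | intermediate
8 | isopropenylmagnesium bromide | CC(=C)[Mg]Br | starting material
9 | (1S,2R,5R)-1-methyl-2-(prop-1-en-2-yl)-4-(trimethylsilyloxy)-6-oxabicyclo[3.2.1]oct-3-en-7-one (formed in the flask, not isolated) | O=C1O[C@H]2C(O[Si](C)(C)C)=C[C@H](C(C)=C)[C@]1(C)C2 | intermediate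
10 | (1S,2R,5R)-1-methyl-2-(prop-1-en-2-yl)-6-oxabicyclo[3.2.1]octane-4,7-dione | O=C1O[C@H]2C(=O)C[C@H](C(C)=C)[C@]1(C)C2 | intermediate
11 | (1'S,2'R,5'R)-1'-methyl-2'-(prop-1-en-2-yl)spiro[1,3-dioxolane-2,4'-[6]oxabicyclo[3.2.1]octan]-7'-one | O=C1O[C@H]2C3(OCCO3)C[C@H](C(C)=C)[C@]1(C)C2 | intermediate
12 | (1'S,2'R,5'R)-1'-methyl-2'-(prop-1-en-2-yl)spiro[1,3-dioxolane-2,4'-[6]oxabicyclo[3.2.1]octan]-7'-ol, anomer mixture | OC1O[C@H]2C3(OCCO3)C[C@H](C(C)=C)[C@]1(C)C2 | intermediate
13 | methyltriphenylphosphonium bromide | C[P+](c1ccccc1)(c1ccccc1)c1ccccc1.[Br-] | starting material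
14 | (6R,8R,9R)-8-ethenyl-8-methyl-9-(prop-1-en-2-yl)-1,4-dioxaspiro[4.5]decan-6-ol | C=C[C@@]1(C)C[C@@H](O)C2(OCCO2)C[C@@H]1C(C)=C | intermediate
15 | (2R,4R,5R)-4-ethenyl-2-hydroxy-4-methyl-5-(prop-1-en-2-yl)cyclohexan-1-one | C=C[C@@]1(C)C[C@@H](O)C(=O)C[C@@H]1C(C)=C | intermediate
16 | (1R,5R,8R)-8-bromo-1-methyl-6-oxabicyclo[3.2.1]oct-2-en-7-one | O=C1O[C@@H]2CC=C[C@@]1(C)[C@H]2Br | intermediate
17 | (1R,5R)-1-methyl-6-oxabicyclo[3.2.1]oct-2-en-7-one | O=C1O[C@@H]2CC=C[C@@]1(C)C2 | intermediate
18 | (1R,5S)-1-methyl-6-oxabicyclo[3.2.1]oct-2-ene-4,7-dione | O=C1O[C@@H]2C(=O)C=C[C@@]1(C)C2 | intermediate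
19 | (1R,2S,5S)-1-methyl-2-(prop-1-en-2-yl)-4-(trimethylsilyloxy)-6-oxabicyclo[3.2.1]oct-3-en-7-one (formed in the flask, not isolated) | O=C1O[C@@H]2C(O[Si](C)(C)C)=C[C@@H](C(C)=C)[C@@]1(C)C2 | intermediate
20 | (1R,2S,5S)-1-methyl-2-(prop-1-en-2-yl)-6-oxabicyclo[3.2.1]octane-4,7-dione | O=C1O[C@@H]2C(=O)C[C@@H](C(C)=C)[C@@]1(C)C2 | intermediate
21 | N'-[(1R,2S,5S)-1-methyl-7-oxo-2-(prop-1-en-2-yl)-6-oxabicyclo[3.2.1]octan-4-ylidene]-4-methylbenzenesulfonohydrazide (formed in the flask, not isolated) | O=C1O[C@@H]2C(=NNS(=O)(=O)c3ccc(C)cc3)C[C@@H](C(C)=C)[C@@]1(C)C2 | intermediate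
22 | (1R,2S,5R)-1-methyl-2-(prop-1-en-2-yl)-6-oxabicyclo[3.2.1]octan-7-one | O=C1O[C@@H]2CC[C@@H](C(C)=C)[C@@]1(C)C2 | intermediate
23 | (1R,2S,5R)-1-methyl-2-(prop-1-en-2-yl)-6-oxabicyclo[3.2.1]octan-7-ol, anomer mixture | OC1O[C@@H]2CC[C@@H](C(C)=C)[C@@]1(C)C2 | intermediate
24 | (1R,3S,4S)-3-ethenyl-3-methyl-4-(prop-1-en-2-yl)cyclohexan-1-ol | C=C[C@]1(C)C[C@H](O)CC[C@H]1C(C)=C | intermediate
25 | (3S,4S)-3-ethenyl-3-methyl-4-(prop-1-en-2-yl)cyclohexan-1-one | C=C[C@]1(C)CC(=O)CC[C@H]1C(C)=C | intermediate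
26 | methyl bromoacetate | COC(=O)CBr | starting material
27 | methyl 2-[(1R,4S,5S)-4-ethenyl-4-methyl-2-oxo-5-(prop-1-en-2-yl)cyclohexyl]acetate | COC(=O)C[C@H]1C[C@@H](C(C)=C)[C@](C)(C=C)CC1=O | intermediate
28 | methyl 2-[(1R,2R,4S,5S)-4-ethenyl-2-hydroxy-4-methyl-5-(prop-1-en-2-yl)cyclohexyl]acetate (as its lithium alkoxide, not isolated) | COC(=O)C[C@H]1C[C@@H](C(C)=C)[C@](C)(C=C)C[C@H]1O | intermediate
29 | (3aR,5S,6S,7aR)-6-ethenyl-6-methyl-5-(prop-1-en-2-yl)hexahydro-1-benzofuran-2(3H)-one | O=C1C[C@H]2C[C@@H](C(C)=C)[C@](C)(C=C)C[C@H]2O1 | intermediate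
30 | N,N-dimethylmethyleneiminium iodide (Eschenmoser's salt) | C=[N+](C)C.[I-] | starting material
31 | (3aR,5S,6S,7aR)-3-[(dimethylamino)methyl]-6-ethenyl-6-methyl-5-(prop-1-en-2-yl)hexahydro-1-benzofuran-2(3H)-one, C3 not assigned (not isolated) | CN(C)CC1C(=O)O[C@@H]2C[C@@](C)(C=C)[C@H](C(C)=C)C[C@H]12 | intermediate
32 | [(3aR,5S,6S,7aR)-6-ethenyl-6-methyl-2-oxo-5-(prop-1-en-2-yl)octahydro-1-benzofuran-3-yl]-N,N,N-trimethylmethanaminium iodide (not isolated) | C[N+](C)(C)CC1C(=O)O[C@@H]2C[C@@](C)(C=C)[C@H](C(C)=C)C[C@H]12.[I-] | intermediate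
33 | (3aR,5S,6S,7aR)-6-ethenyl-6-methyl-3-methylidene-5-(prop-1-en-2-yl)hexahydro-1-benzofuran-2(3H)-one | C=C1C(=O)O[C@@H]2C[C@@](C)(C=C)[C@H](C(C)=C)C[C@H]12 | intermediate
34 | prop-2-en-1-yl 2-(diethoxyphosphoryl)acetate | C=CCOC(=O)CP(=O)(OCC)OCC | starting material
35 | tert-butyl bromoacetate | CC(C)(C)OC(=O)CBr | starting material
36 | 4-tert-butyl 1-prop-2-en-1-yl 2-(diethoxyphosphoryl)butanedioate (racemic) | C=CCOC(=O)C(CC(=O)OC(C)(C)C)P(=O)(OCC)OCC | intermediate
37 | 3-(diethoxyphosphoryl)-4-oxo-4-(prop-2-en-1-yloxy)butanoic acid (racemic) | C=CCOC(=O)C(CC(=O)O)P(=O)(OCC)OCC | intermediate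
38 | N-hydroxyphthalimide | ON1C(=O)c2ccccc2C1=O | starting material
39 | 4-(1,3-dioxoisoindolin-2-yl) 1-prop-2-en-1-yl 2-(diethoxyphosphoryl)butanedioate (racemic) | C=CCOC(=O)C(CC(=O)ON1C(=O)c2ccccc2C1=O)P(=O)(OCC)OCC | intermediate
40 | prop-2-en-1-yl 2-(diethoxyphosphoryl)-4-[(3S,3aR,5S,6S,7aR)-6-ethenyl-6-methyl-2-oxo-5-(prop-1-en-2-yl)octahydro-1-benzofuran-3-yl]butanoate (epimers at the phosphonate carbon) | C=CCOC(=O)C(CC[C@@H]1C(=O)O[C@@H]2C[C@@](C)(C=C)[C@H](C(C)=C)C[C@H]12)P(=O)(OCC)OCC | intermediate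
41 | 2-(diethoxyphosphoryl)-4-[(3S,3aR,5S,6S,7aR)-6-ethenyl-6-methyl-2-oxo-5-(prop-1-en-2-yl)octahydro-1-benzofuran-3-yl]butanoic acid (epimers at the phosphonate carbon) | OC(=O)C(CC[C@@H]1C(=O)O[C@@H]2C[C@@](C)(C=C)[C@H](C(C)=C)C[C@H]12)P(=O)(OCC)OCC | intermediate
42 | (1R,3R,4R)-3-ethenyl-3-methyl-6-oxo-4-(prop-1-en-2-yl)cyclohexyl 2-(diethoxyphosphoryl)-4-[(3S,3aR,5S,6S,7aR)-6-ethenyl-6-methyl-2-oxo-5-(prop-1-en-2-yl)octahydro-1-benzofuran-3-yl]butanoate (epimers at the phosphonate carbon) | C=C[C@@]1(C)C[C@@H](OC(=O)C(CC[C@@H]2C(=O)O[C@@H]3C[C@@](C)(C=C)[C@H](C(C)=C)C[C@H]23)P(=O)(OCC)OCC)C(=O)C[C@@H]1C(C)=C | intermediate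
43 | (3S,3aR,5S,6S,7aR)-6-ethenyl-3-{2-[(5R,6R,7aR)-6-ethenyl-6-methyl-2-oxo-5-(prop-1-en-2-yl)-2,4,5,6,7,7a-hexahydro-1-benzofuran-3-yl]ethyl}-6-methyl-5-(prop-1-en-2-yl)hexahydro-1-benzofuran-2(3H)-one (CNP0332736.1) | C=C[C@@]1(C)C[C@H]2OC(=O)C(CC[C@@H]3C(=O)O[C@@H]4C[C@@](C)(C=C)[C@H](C(=C)C)C[C@H]34)=C2C[C@@H]1C(=C)C | target

**Step count and risks**

Total: 27 steps. Longest linear sequence: 16 steps (1, 10–20, 24–27).

Steps most likely to fail:

1. Step 24. The primary radical may be reduced or may oligomerise before it is captured by the precious acceptor, and hydrogen transfer to the lactone radical may not be fully face-selective. Fallback with reversed roles of the partners: setting out from 33, conjugate addition of benzeneselenol ((PhSe)2, NaBH4, EtOH) should give the (3S)-3-[(phenylselanyl)methyl] lactone F1, with C11' set by protonation on the convex face. In parallel 34 is condensed with paraformaldehyde (piperidine, then acid-promoted elimination) to prop-2-en-1-yl 2-(diethoxyphosphoryl)prop-2-enoate F2. Bu3SnH/AIBN then generates the C13' radical from F1, which adds to the doubly activated alkene of F2, and the route is rejoined at 40.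

2. Step 14. Hydrazone formation at the hindered ketone beside the bridgehead may be slow, and the borane reduction may stall or give elimination products. Fallback by radical deoxygenation of the alcohol: setting out from 20, NaBH4 (MeOH, 0 °C) should give the 4-hydroxy lactone F3 (either carbinol epimer serves). 1,1'-Thiocarbonyldiimidazole converts it into the imidazole-1-carbothioate F4, and Bu3SnH/AIBN (toluene, 110 °C; Barton–McCombie) removes the oxygen, returning to the route at 22.

3. Step 4 (its mirror image, step 12, carries the same risk). Oxygen may be delivered to the other terminus of the allyl radical, giving the transposed enone, or the oxidation may stop at the peroxide or alcohol stage. Fallback through a pericyclic, regiospecific path: setting out from 6, SeO2 (catalytic) with t-BuOOH oxidises by an ene reaction and [2,3] shift and can only place oxygen at C4, giving the allylic alcohol F5. Dess–Martin oxidation then returns to the route at 7. In the mirror-image series the same two operations lead from 17 through the enantiomeric alcohol F6 back to 18.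

**Further compounds**

F1 | step 24 | (3S,3aR,5S,6S,7aR)-6-ethenyl-6-methyl-3-[(phenylselanyl)methyl]-5-(prop-1-en-2-yl)hexahydro-1-benzofuran-2(3H)-one | c1ccccc1[Se]C[C@@H]1C(=O)O[C@@H]2C[C@@](C)(C=C)[C@H](C(C)=C)C[C@H]12
F2 | step 24 | prop-2-en-1-yl 2-(diethoxyphosphoryl)prop-2-enoate | C=CCOC(=O)C(=C)P(=O)(OCC)OCC
F3 | step 14 | (1R,2S,5S)-4-hydroxy-1-methyl-2-(prop-1-en-2-yl)-6-oxabicyclo[3.2.1]octan-7-one (C4 epimer not assigned) | O=C1O[C@@H]2C(O)C[C@@H](C(C)=C)[C@@]1(C)C2
F4 | step 14 | O-[(1R,2S,5S)-1-methyl-7-oxo-2-(prop-1-en-2-yl)-6-oxabicyclo[3.2.1]octan-4-yl] 1H-imidazole-1-carbothioate | O=C1O[C@@H]2C(OC(=S)n3ccnc3)C[C@@H](C(C)=C)[C@@]1(C)C2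
F5 | step 4 | (1S,5R)-4-hydroxy-1-methyl-6-oxabicyclo[3.2.1]oct-2-en-7-one (C4 epimer not assigned) | O=C1O[C@H]2C(O)C=C[C@]1(C)C2
F6 | step 12 | (1R,5S)-4-hydroxy-1-methyl-6-oxabicyclo[3.2.1]oct-2-en-7-one (C4 epimer not assigned) | O=C1O[C@@H]2C(O)C=C[C@@]1(C)C2
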